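(The data stem from a simulated flask on assumed constants; the scatter is artificial.)

At late times substrate and intermediate A stop acting as two species and fall together, and this can be read from the readings without any fit.

| flask | substrate | remark | time |
|---|---|---|---|
| south | 12 mM | run made earlier |  |
| north | 18 mM | run made earlier |  |
| beta | 24 mM |  | 3.0 d |
| eta | 24 mM |  | 6.0 d |

| run | time / d | target / % | intermediate C / % | intermediate A / % | intermediate E / % | intermediate B / % | substrate / % |
|---|---|---|---|---|---|---|---|
| south | 0.500 | 0.1 | 1.9 | 20.8 | 4.0 | 8.0 | 66.9 |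
| south | 1.04 | 0.4 | 6.3 | 23.5 | 8.6 | 10.7 | 51.5 |
| south | 1.67 | 0.9 | 8.9 | 21.2 | 13.3 | 13.7 | 41.9 |
| south | 2.08 | 0 | 11.2 | 18.9 | 15.4 | 14.2 | 35.8 |
| south | 2.50 | 0.7 | 12.2 | 17.2 | 19.1 | 15.1 | 32.4 |
| south | 3.00 | 1.0 | 13.3 | 15.2 | 22.8 | 16.9 | 27.4 |
| north | 0.500 | 0.1 | 2.2 | 21.0 | 3.3 | 7.1 | 67.0 |
| north | 1.04 | 0.6 | 5.7 | 23.8 | 7.8 | 10.9 | 51.0 |
| north | 1.67 | 0.2 | 9.4 | 20.9 | 13.7 | 13.1 | 40.9 |
| north | 2.08 | 0.6 | 10.4 | 19.4 | 15.1 | 13.9 | 36.7 |
| north | 2.50 | 1.0 | 11.5 | 16.8 | 18.9 | 16.2 | 31.5 |
| north | 3.00 | 1.0 | 12.5 | 14.9 | 22.3 | 16.8 | 27.9 |

(standard deviation of a reading: 0.5 percentage points)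

- which of these there is most of at the end, counted by the substrate in it, beta (intermediate E / intermediate B / intermediate C / substrate / intermediate A)
- which of these there is most of at the end, counted by the substrate in it, eta (intermediate E / intermediate B / intermediate C / substrate / intermediate A)
- the largest of these amounts at the end, in percent of the substrate charged, beta
- the largest of these amounts at the end, in percent of the substrate charged, eta

- the numbers in the tables scatter with a standard deviation of 0.5 percentage points
- steps under discussion: substrate <-> intermediate A; substrate -> intermediate B; intermediate A <-> intermediate C; intermediate C -> intermediate D; intermediate B <-> intermediate E; intermediate D -> target; target -> intermediate E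

I take the mean of the south and north runs, which agree within scatter, and set up two columns:

| time | c(intermediate A)/c(substrate) | c(substrate)+c(intermediate A) |
|---|---|---|
| 0.500 d | 0.312 | 87.9 % |
| 1.67 d | 0.508 | 62.5 % |
| 2.50 d | 0.532 | 48.9 % |
| 3.00 d | 0.544 | 42.7 % |

The first column climbs and then levels off, so I treat the first step as a pre-equilibrium. The second column then falls as one pool, and its rows at 1.67 d and 3.00 d give 2.42 d, the pair half-life: the time in which substrate and intermediate A together drop to half.

Beta ends at the time of the last row, so it repeats those runs. For eta, my reckoning takes the pool down to 18.1 %, and the ratio leaves 11.7 % as substrate. That is less than the 22.6 % of intermediate E already read at 3.00 d, so substrate loses its lead.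

The forecast, reasoning “so the kinetics look first-order”, gives substrate at 27.7 % (26.8 % to 28.6 %) for beta and intermediate E at 39 % (35 % to 44 %) for eta.

The flasks give substrate at 27.7 % in beta and intermediate E at 34.6 % in eta.

    substrate ⇌ intermediate A (K = 0.560, k = 0.0330 /h)
    substrate → intermediate B (k = 0.0110 /h)
    intermediate A ⇌ intermediate C (K = 16.0, k = 0.0140 /h)
    intermediate C → intermediate D (k = 0.0110 /h)
    intermediate B ⇌ intermediate E (K = 1.60, k = 0.0680 /h)
    intermediate D → target (k = 0.0110 /h)
    target → intermediate E (k = 0.0240 /h)

The first step relaxes with a half-life of 0.314 d, short against 3.0 d, and eta holds 11.9 % of substrate where the pair half-life gave 11.7 %. Intermediate E ends higher in eta than in beta because of the difference in time: 22.0 % at the time of beta against 34.6 % in eta. Carried to the same flask read at 10 d, the pair half-life and the ratio give 3.72 % of substrate, and that flask holds 4.01 %.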